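**Plan**

1. Retrosynthesis: the C8 acetate and the C13 acid are folded back into a δ-lactone (C8–O–C13), the C18 acid is traced to a CH2OSi group and a 3β-hydroxyl is added; the tricycle is then cut at C4–C5, C9–C10 and C8–O to give a linear (2S,3S)-epoxy (E,E)-dienoic acid.
2. Enabling feature: a trans-decalin with axial methyls on C4, C8 and C10, the C18 carbon equatorial on C4, and the C8 oxygen 1,5 to the C13 carboxyl. This is the chair–chair folding pattern of an all-E farnesyl chain extended by two acid carbons.
3. Forward, chain first: farnesol → bromide → malonate → ethyl farnesylacetate; the terminal (E)-methyl is hydroxylated, the allylic alcohol is epoxidised, silylated, and the ester is saponified.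
4. One Lewis-acid step then closes ring A, ring B and the δ-lactone, in that order.
5. End game: radical removal of the C3 oxygen, C18 taken to the acid, lactone opened and both acids benzylated, tertiary C8 alcohol acetylated, hydrogenolysis.
6. Stereochemistry: the single Sharpless epoxide (L-(+)-tartrate) sets C3 and thereby the absolute sense of folding; the E-alkenes and anti additions set C4, C5, C8, C9 and C10; C3 is erased afterwards.

Key step: step 8

Remark: labdane numbering is used (C18 = 4α-equatorial carbon, C19 = 4β-methyl, C20 on C10, C17 on C8, side chain C11–C13), so the target is read as (4R,5R,8R,9R,10S)-8α-acetoxy-14,15,16-trinorlabdane-13,18-dioic acid; the C18 oxygen is carried as a tert-butyldiphenylsilyl ether, chosen for its resistance to Lewis acid and its low basicity.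

**Route**

Step 1
Reactants: 1 (2E,6E)-farnesol
Product: 2 (2E,6E)-farnesyl bromide
Conditions: PBr3 (0.4 equiv), Et2O, −10 → 0 °C
Reagents that add atoms: phosphorus tribromide, BrP(Br)Br
Why: Bromination of a primary allylic alcohol with PBr3 proceeds by SN2 displacement of the phosphite ester at low temperature, so the two E-alkenes should be kept and allylic transposition stays minor.

Step 2
Reactants: 2 (2E,6E)-farnesyl bromide; 3 diethyl malonate
Product: 5 diethyl 2-[(2E,6E)-3,7,11-trimethyldodeca-2,6,10-trienyl]malonate, via sodium diethyl malonate 4 (not isolated)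
Conditions: NaH, THF, 0 °C (3 in excess); then 2, 0 °C → rt
Reagents that add atoms: diethyl malonate 3, CCOC(=O)CC(=O)OCC
Why: Malonic ester alkylation, in which the soft enolate attacks the primary allylic bromide by SN2 at the α-carbon and the excess of malonate should suppress dialkylation.

Step 3
Reactants: 5 diethyl 2-[(2E,6E)-3,7,11-trimethyldodeca-2,6,10-trienyl]malonate
Product: 6 ethyl (4E,8E)-5,9,13-trimethyltetradeca-4,8,12-trienoate (ethyl farnesylacetate)
Conditions: LiCl, H2O, DMSO, 150–160 °C
Reagents that add atoms: none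
Why: Krapcho dealkoxycarbonylation removes one ester group of a mono-substituted malonate under neutral conditions that leave the trisubstituted alkenes untouched.

Step 4
Reactants: 6 ethyl (4E,8E)-5,9,13-trimethyltetradeca-4,8,12-trienoate
Product: 7 ethyl (4E,8E,12E)-14-hydroxy-5,9,13-trimethyltetradeca-4,8,12-trienoate
Conditions: SeO2 (cat.), t-BuOOH, salicylic acid (cat.), CH2Cl2, 0 °C → rt, stopped at partial conversion
Reagents that add atoms: selenium dioxide (oxygen carrier), O=[Se]=O; tert-butyl hydroperoxide (terminal oxidant), CC(C)(C)OO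
Why: Riley allylic oxidation in its catalytic SeO2/t-BuOOH form (ene reaction, then [2,3]-sigmatropic shift) attacks the terminal gem-dimethyl alkene, the most accessible one, at its (E)-methyl, so the CH2OH should stand trans to the chain.

Step 5
Reactants: 7 ethyl (4E,8E,12E)-14-hydroxy-5,9,13-trimethyltetradeca-4,8,12-trienoate
Product: 8 ethyl (4E,8E)-11-[(2S,3S)-3-(hydroxymethyl)-3-methyloxiran-2-yl]-5,9-dimethylundeca-4,8-dienoate
Conditions: Ti(OiPr)4 (cat.), L-(+)-diethyl tartrate (cat.), t-BuOOH, 4 Å MS, CH2Cl2, −20 °C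
Reagents that add atoms: tert-butyl hydroperoxide, CC(C)(C)OO
Why: Sharpless asymmetric epoxidation touches only the allylic alcohol, and with L-(+)-tartrate oxygen is delivered to the face of an (E)-allylic alcohol that gives the (2S,3S)-epoxy alcohol, which sets the later C3 and the cis/trans relation of the C4 substituents.

Step 6
Reactants: 8 ethyl (4E,8E)-11-[(2S,3S)-3-(hydroxymethyl)-3-methyloxiran-2-yl]-5,9-dimethylundeca-4,8-dienoate
Product: 9 ethyl (4E,8E)-11-[(2S,3S)-3-[(tert-butyldiphenylsilyloxy)methyl]-3-methyloxiran-2-yl]-5,9-dimethylundeca-4,8-dienoate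
Conditions: TBDPSCl, imidazole, CH2Cl2, 0 °C → rt
Reagents that add atoms: tert-butyl(chloro)diphenylsilane, CC(C)(C)[Si](Cl)(c1ccccc1)c1ccccc1
Why: Imidazole-mediated silylation of the primary hydroxyl is fast and neutral, so the epoxide and the ester should be unaffected.

Step 7
Reactants: 9 ethyl (4E,8E)-11-[(2S,3S)-3-[(tert-butyldiphenylsilyloxy)methyl]-3-methyloxiran-2-yl]-5,9-dimethylundeca-4,8-dienoate
Product: 11 (4E,8E)-11-[(2S,3S)-3-[(tert-butyldiphenylsilyloxy)methyl]-3-methyloxiran-2-yl]-5,9-dimethylundeca-4,8-dienoic acid, via lithium carboxylate 10 (not isolated)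
Conditions: LiOH·H2O, THF/MeOH/H2O, rt; then cold 10% aq. citric acid to pH 5, extraction, used at once
Reagents that add atoms: lithium hydroxide, [Li+].[OH-]
Why: Saponification (BAc2) of the unhindered ethyl ester spares the trisubstituted epoxide and the silyl ether, and the mild acidification should free the acid without opening the oxirane.

Step 8
Reactants: 11 (4E,8E)-11-[(2S,3S)-3-[(tert-butyldiphenylsilyloxy)methyl]-3-methyloxiran-2-yl]-5,9-dimethylundeca-4,8-dienoic acid
Product: 12 3β-hydroxy-18-(tert-butyldiphenylsilyloxy)-14,15,16-trinorlabdan-13,8α-olide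
Conditions: SnCl4 (1.5 equiv, promoter), CH2Cl2 (high dilution), −78 °C; sat. aq. NaHCO3
Reagents that add atoms: none
Why: SnCl4 binds the oxirane oxygen and the bond to the tertiary carbon C4 breaks as C5 of the C5=C10 alkene attacks C4 from the rear; the charge then passes through C10 and C8 by antiperiplanar additions across the two E-trisubstituted alkenes and is quenched at C8 by the carboxyl oxygen, whose proton ends on the C3 oxygen. The closest known reaction types are the Lewis acid-initiated epoxy-polyene polycyclisation and the carboxyl-terminated cyclisation of farnesyl-type acids to fused lactones. Ring A closes 6-endo (both oxirane carbons and both carbons of the C5=C10 alkene lie in the ring), ring B closes 6-endo at the C9=C8 alkene, and the δ-lactone closes by Markovnikov capture of the C8 cation, 6-endo with respect to the C8=C9 alkene of the γ,δ-unsaturated acid. C3 is carried over from the epoxide and, equatorial in the chair–chair array, decides which face of the C5=C10 alkene reaches C4, so the absolute sense follows from it; C4 is set by inversion, the group trans to C2 on the oxirane (CH2OSi) becoming 4α-equatorial and the methyl 4β-axial; C5/C10 (5α-H, 10β-methyl) and C9/C8 (9α-H, 8β-methyl, 8α-oxygen, trans-fused lactone) follow from anti addition across the E-alkenes. The step needs opening at C4 and not at C3, chair–chair and not boat folding, and oxygen capture instead of proton loss; the tertiary nature of C4, the all-E geometry, the 1,5 placing of the carboxyl on C8 and the bulky, weakly basic silyl ether, which neither chelates tin nor attacks C4, should secure these.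

Step 9
Reactants: 12 3β-hydroxy-18-(tert-butyldiphenylsilyloxy)-14,15,16-trinorlabdan-13,8α-olide
Product: 13 3β-(phenoxythiocarbonyloxy)-18-(tert-butyldiphenylsilyloxy)-14,15,16-trinorlabdan-13,8α-olide
Conditions: PhOC(S)Cl, DMAP, MeCN, rt → 40 °C
Reagents that add atoms: O-phenyl chlorothionoformate, S=C(Cl)Oc1ccccc1
Why: DMAP-mediated thioacylation (first half of the Barton–McCombie deoxygenation) works on hindered secondary alcohols under non-basic conditions that leave the lactone and the silyl ether alone.

Step 10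
Reactants: 13 3β-(phenoxythiocarbonyloxy)-18-(tert-butyldiphenylsilyloxy)-14,15,16-trinorlabdan-13,8α-olide
Product: 14 18-(tert-butyldiphenylsilyloxy)-14,15,16-trinorlabdan-13,8α-olide
Conditions: Bu3SnH, AIBN (cat.), toluene, 100–110 °C
Reagents that add atoms: none
Why: Barton–McCombie radical deoxygenation fragments the thionocarbonate to a secondary C3 radical that is reduced by the stannane, and no stereocentre of the final compound is involved.

Step 11
Reactants: 14 18-(tert-butyldiphenylsilyloxy)-14,15,16-trinorlabdan-13,8α-olide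
Product: 15 18-hydroxy-14,15,16-trinorlabdan-13,8α-olide
Conditions: TBAF, AcOH (1 equiv), THF, rt → 45 °C
Reagents that add atoms: none
Why: Fluoride desilylation buffered with acetic acid cleaves the neopentyl silyl ether while the δ-lactone should survive the weakly basic medium.

Step 12
Reactants: 15 18-hydroxy-14,15,16-trinorlabdan-13,8α-olide
Product: 17 14,15,16-trinorlabdan-13,8α-olid-18-oic acid, via 18-oxo lactone 16 (not isolated)
Conditions: Jones reagent (CrO3, aq. H2SO4), acetone, 0 °C → rt
Reagents that add atoms: water (from the aqueous Jones reagent, adds to the intermediate aldehyde as its hydrate), O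
Why: Jones oxidation takes a neopentyl primary alcohol through the aldehyde to the acid, the lactone is stable to the acidic medium, and the quaternary C4 cannot epimerise.

Step 13
Reactants: 17 14,15,16-trinorlabdan-13,8α-olid-18-oic acid
Product: 19 dibenzyl 8α-hydroxy-14,15,16-trinorlabdane-13,18-dioate, via dipotassium hydroxy-dicarboxylate 18 (not isolated)
Conditions: KOH (2.2 equiv), MeOH/H2O, 65 °C; evaporation to dryness; BnBr, DMF, rt
Reagents that add atoms: potassium hydroxide, [K+].[OH-]; benzyl bromide, BrCc1ccccc1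
Why: Saponification opens the lactone at the acyl carbon, so C8 keeps its oxygen and configuration, and O-alkylation of the two carboxylates with benzyl bromide without acidification avoids relactonisation of the free hydroxy acid.

Step 14
Reactants: 19 dibenzyl 8α-hydroxy-14,15,16-trinorlabdane-13,18-dioate
Product: 20 dibenzyl 8α-acetoxy-14,15,16-trinorlabdane-13,18-dioate
Conditions: Ac2O, DMAP, Et3N, CH2Cl2, rt → 40 °C
Reagents that add atoms: acetic anhydride, CC(=O)OC(C)=O
Why: Steglich-type DMAP-catalysed acylation is the standard way to acetylate tertiary alcohols, and it acylates on oxygen with retention at C8.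

Step 15
Reactants: 20 dibenzyl 8α-acetoxy-14,15,16-trinorlabdane-13,18-dioate
Product: 21 (4R,5R,8R,9R,10S)-8α-acetoxy-14,15,16-trinorlabdane-13,18-dioic acid
Conditions: H2 (1 atm), 10% Pd/C, EtOAc, rt
Reagents that add atoms: none
Why: Catalytic hydrogenolysis removes both benzyl esters under neutral conditions, so the tertiary acetate should neither eliminate nor be displaced by the liberated C13 acid.

**Compound list**

1 | (2E,6E)-farnesol | CC(C)=CCC/C(C)=C/CC/C(C)=C/CO | starting material
2 | (2E,6E)-farnesyl bromide | CC(C)=CCC/C(C)=C/CC/C(C)=C/CBr | intermediate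
3 | diethyl malonate | CCOC(=O)CC(=O)OCC | starting material
4 | sodium diethyl malonate | [Na+].CCOC(=O)[CH-]C(=O)OCC | intermediate
5 | diethyl 2-[(2E,6E)-3,7,11-trimethyldodeca-2,6,10-trienyl]malonate | CC(C)=CCC/C(C)=C/CC/C(C)=C/CC(C(=O)OCC)C(=O)OCC | intermediate
6 | ethyl (4E,8E)-5,9,13-trimethyltetradeca-4,8,12-trienoate | CC(C)=CCC/C(C)=C/CC/C(C)=C/CCC(=O)OCC | intermediate
7 | ethyl (4E,8E,12E)-14-hydroxy-5,9,13-trimethyltetradeca-4,8,12-trienoate | OC/C(C)=C/CC/C(C)=C/CC/C(C)=C/CCC(=O)OCC | intermediate
8 | ethyl (4E,8E)-11-[(2S,3S)-3-(hydroxymethyl)-3-methyloxiran-2-yl]-5,9-dimethylundeca-4,8-dienoate | CCOC(=O)CC/C=C(C)/CC/C=C(C)/CC[C@@H]1O[C@@]1(C)CO | intermediate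
9 | ethyl (4E,8E)-11-[(2S,3S)-3-[(tert-butyldiphenylsilyloxy)methyl]-3-methyloxiran-2-yl]-5,9-dimethylundeca-4,8-dienoate | CCOC(=O)CC/C=C(C)/CC/C=C(C)/CC[C@@H]1O[C@@]1(C)CO[Si](c2ccccc2)(c2ccccc2)C(C)(C)C | intermediate
10 | lithium (4E,8E)-11-[(2S,3S)-3-[(tert-butyldiphenylsilyloxy)methyl]-3-methyloxiran-2-yl]-5,9-dimethylundeca-4,8-dienoate | [Li+].[O-]C(=O)CC/C=C(C)/CC/C=C(C)/CC[C@@H]1O[C@@]1(C)CO[Si](c2ccccc2)(c2ccccc2)C(C)(C)C | intermediate
11 | (4E,8E)-11-[(2S,3S)-3-[(tert-butyldiphenylsilyloxy)methyl]-3-methyloxiran-2-yl]-5,9-dimethylundeca-4,8-dienoic acid | OC(=O)CC/C=C(C)/CC/C=C(C)/CC[C@@H]1O[C@@]1(C)CO[Si](c2ccccc2)(c2ccccc2)C(C)(C)C | intermediate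
12 | 3β-hydroxy-18-(tert-butyldiphenylsilyloxy)-14,15,16-trinorlabdan-13,8α-olide | O=C1CC[C@H]2[C@](C)(O1)CC[C@@H]3[C@]2(C)CC[C@H](O)[C@@]3(C)CO[Si](c4ccccc4)(c4ccccc4)C(C)(C)C | intermediate
13 | 3β-(phenoxythiocarbonyloxy)-18-(tert-butyldiphenylsilyloxy)-14,15,16-trinorlabdan-13,8α-olide | O=C1CC[C@H]2[C@](C)(O1)CC[C@@H]3[C@]2(C)CC[C@H](OC(=S)Oc4ccccc4)[C@@]3(C)CO[Si](c5ccccc5)(c5ccccc5)C(C)(C)C | intermediate
14 | 18-(tert-butyldiphenylsilyloxy)-14,15,16-trinorlabdan-13,8α-olide | O=C1CC[C@H]2[C@](C)(O1)CC[C@@H]3[C@]2(C)CCC[C@@]3(C)CO[Si](c4ccccc4)(c4ccccc4)C(C)(C)C | intermediate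
15 | 18-hydroxy-14,15,16-trinorlabdan-13,8α-olide | O=C1CC[C@H]2[C@](C)(O1)CC[C@@H]3[C@]2(C)CCC[C@@]3(C)CO | intermediate
16 | 18-oxo-14,15,16-trinorlabdan-13,8α-olide | O=C1CC[C@H]2[C@](C)(O1)CC[C@@H]3[C@]2(C)CCC[C@@]3(C)C=O | intermediate
17 | 14,15,16-trinorlabdan-13,8α-olid-18-oic acid | O=C1CC[C@H]2[C@](C)(O1)CC[C@@H]3[C@]2(C)CCC[C@@]3(C)C(=O)O | intermediate
18 | dipotassium 8α-hydroxy-14,15,16-trinorlabdane-13,18-dioate | [K+].[K+].[O-]C(=O)CC[C@H]1[C@](C)(O)CC[C@@H]2[C@]1(C)CCC[C@@]2(C)C([O-])=O | intermediate
19 | dibenzyl 8α-hydroxy-14,15,16-trinorlabdane-13,18-dioate | O=C(OCc1ccccc1)CC[C@H]2[C@](C)(O)CC[C@@H]3[C@]2(C)CCC[C@@]3(C)C(=O)OCc4ccccc4 | intermediate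
20 | dibenzyl 8α-acetoxy-14,15,16-trinorlabdane-13,18-dioate | CC(=O)O[C@]1(C)CC[C@@H]2[C@](C)(CCC[C@@]2(C)C(=O)OCc3ccccc3)[C@H]1CCC(=O)OCc4ccccc4 | intermediate
21 | (4R,5R,8R,9R,10S)-8α-acetoxy-14,15,16-trinorlabdane-13,18-dioic acid | CC(=O)O[C@]1(C)CC[C@@H]2[C@](C)(CCC[C@@]2(C)C(=O)O)[C@H]1CCC(=O)O | target

**Totals and risks**

Total step count: 15. Longest linear sequence: 15 steps (1 → 21).

Steps most likely to fail:

Step 8. The cascade may stop early by proton loss after one or two rings, the activated oxirane may be opened by chloride or undergo a 1,2-hydride shift because the neighbouring silyloxymethyl group slows ionisation at C4, or the tin-bound carboxyl may fail to capture C8. The fallback separates ring formation from lactonisation and opens the epoxide homolytically. It sets out from 9: titanocene(III) chloride (Cp2TiCl2, Mn dust, THF, rt) should open the oxirane to the tertiary C4 radical, close rings A and B by 6-endo radical additions through the same chair–chair array, and end by titanium-mediated β-hydride loss to give ethyl 3β-hydroxy-18-(tert-butyldiphenylsilyloxy)-14,15,16-trinorlabd-8(17)-en-13-oate F1. In this radical manifold C4 is expected to place the larger silyloxymethyl group equatorial, which would have to be confirmed. Saponification (LiOH, aq. THF/MeOH) should give 3β-hydroxy-18-(tert-butyldiphenylsilyloxy)-14,15,16-trinorlabd-8(17)-en-13-oic acid F2. Brønsted-acid hydrolactonisation (cat. TsOH, CH2Cl2 or toluene) should then protonate the exocyclic alkene to the C8 cation, which the carboxyl traps on the equatorial α-face, and the sequence comes back to the route at 12.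

Step 4. Allylic oxidation may be poorly site-selective among three trisubstituted alkenes (attack at internal allylic CH2 groups) and may over-oxidise to the enal. The fallback builds the (E)-allylic alcohol by olefination instead of C–H oxidation. It sets out from 6: NBS in aqueous THF at 0 °C should give the terminal bromohydrin ethyl (4E,8E)-12-bromo-13-hydroxy-5,9,13-trimethyltetradeca-4,8-dienoate F3, closed with K2CO3 in EtOH to the racemic terminal epoxide ethyl (4E,8E)-11-(3,3-dimethyloxiran-2-yl)-5,9-dimethylundeca-4,8-dienoate F4. Periodic acid (H5IO6, Et2O/THF) should cleave this to ethyl (4E,8E)-5,9-dimethyl-12-oxododeca-4,8-dienoate F5. Wittig olefination with 2-(triphenylphosphoranylidene)propanal (toluene, 80 °C) should give the E-enal ethyl (4E,8E,12E)-5,9,13-trimethyl-14-oxotetradeca-4,8,12-trienoate F6, and Luche reduction (NaBH4, CeCl3·7H2O, EtOH, 0 °C), which spares the ethyl ester, comes back to the route at 7.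

Step 14. Acylation of the hindered tertiary C8 hydroxyl may be outrun by its attack on the δ-benzyl ester (relactonisation with loss of benzyl alcohol) or by elimination. The fallback removes the ester carbonyl before the acetylation and restores both acids at the end. It sets out from 15: LiAlH4 (THF, 0 °C → rt) should reduce the lactone to 14,15,16-trinorlabdane-8α,13,18-triol F7. Exhaustive acetylation (Ac2O, DMAP, Et3N, 40 °C) should give 8α,13,18-triacetoxy-14,15,16-trinorlabdane F8. Mild methanolysis (K2CO3, MeOH, rt) should remove only the two primary acetates to give 8α-acetoxy-14,15,16-trinorlabdane-13,18-diol F9. Oxidation of both primary alcohols under near-neutral conditions (TEMPO cat., NaClO2, NaOCl cat., MeCN/phosphate buffer pH 6.7) comes back to the route at 21.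

**Further compounds**

F1 | step 8 | ethyl 3β-hydroxy-18-(tert-butyldiphenylsilyloxy)-14,15,16-trinorlabd-8(17)-en-13-oate | CCOC(=O)CC[C@H]1C(=C)CC[C@@H]2[C@]1(C)CC[C@H](O)[C@@]2(C)CO[Si](c3ccccc3)(c3ccccc3)C(C)(C)C
F2 | step 8 | 3β-hydroxy-18-(tert-butyldiphenylsilyloxy)-14,15,16-trinorlabd-8(17)-en-13-oic acid | OC(=O)CC[C@H]1C(=C)CC[C@@H]2[C@]1(C)CC[C@H](O)[C@@]2(C)CO[Si](c3ccccc3)(c3ccccc3)C(C)(C)C
F3 | step 4 | ethyl (4E,8E)-12-bromo-13-hydroxy-5,9,13-trimethyltetradeca-4,8-dienoate (racemic) | CC(C)(O)C(Br)CC/C(C)=C/CC/C(C)=C/CCC(=O)OCC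
F4 | step 4 | ethyl (4E,8E)-11-(3,3-dimethyloxiran-2-yl)-5,9-dimethylundeca-4,8-dienoate (racemic) | CC1(C)OC1CC/C(C)=C/CC/C(C)=C/CCC(=O)OCC
F5 | step 4 | ethyl (4E,8E)-5,9-dimethyl-12-oxododeca-4,8-dienoate | O=CCC/C(C)=C/CC/C(C)=C/CCC(=O)OCC
F6 | step 4 | ethyl (4E,8E,12E)-5,9,13-trimethyl-14-oxotetradeca-4,8,12-trienoate | O=C/C(C)=C/CC/C(C)=C/CC/C(C)=C/CCC(=O)OCC
F7 | step 14 | 14,15,16-trinorlabdane-8α,13,18-triol | OCCC[C@H]1[C@](C)(O)CC[C@@H]2[C@]1(C)CCC[C@@]2(C)CO
F8 | step 14 | 8α,13,18-triacetoxy-14,15,16-trinorlabdane | CC(=O)OCCC[C@H]1[C@](C)(OC(C)=O)CC[C@@H]2[C@]1(C)CCC[C@@]2(C)COC(C)=O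
F9 | step 14 | 8α-acetoxy-14,15,16-trinorlabdane-13,18-diol | OCCC[C@H]1[C@](C)(OC(C)=O)CC[C@@H]2[C@]1(C)CCC[C@@]2(C)CO
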